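Picture a one-step world: every starting material becomes target, however it is added. This flask has a second road, so measure it.

| setting | ash | oak | summer | autumn | noon | midnight |
|---|---|---|---|---|---|---|
| starting material | 0.070 M | 0.14 M | 0.070 M | 0.070 M (fed, over 3.0 min) | 0.070 M (fed, over 3.0 min) | 0.070 M |
| partner | 0.21 M | 0.21 M | 0.210 M (in portions, 4, over 3.0 min) | 0.210 M | 0.210 M | 0.210 M (fed, over 3.0 min) |
| second substrate | 0.070 M | 0.070 M | 0.0700 M | 0.0700 M | 0.0700 M | 0.0700 M |
| precatalyst | 0.98 mM | 0.98 mM | 0.98 mM | 0.98 mM | 0.98 mM | 0.98 mM |
| temperature | 5 °C | 5 °C | 5 °C | 5 °C |  | 5 °C |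
| remark | run made earlier | run made earlier | first portion at the start, last at 3.0 min | all else is in the flask from the start; the feed brings no volume worth counting | the addition at −15 °C, then warmed to 5 °C; the feed brings no volume worth counting | all else is in the flask from the start; the feed brings no volume worth counting |
| time |  |  | 15 min | 15 min | 15 min | 15 min |

| run | time / min | target / % | starting material / % |
|---|---|---|---|
| ash | 1.33 | 6.2 | 37.4 |
| ash | 2.00 | 9.7 | 27.0 |
| ash | 3.00 | 13.4 | 18.5 |
| ash | 4.00 | 15.7 | 14.2 |
| ash | 6.00 | 19.0 | 8.5 |
| ash | 10.0 | 21.0 | 4.6 |
| ash | 15.0 | 23.0 | 2.3 |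
| oak | 0.167 | 0.2 | 72.5 |
| oak | 0.500 | 0.6 | 47.5 |
| oak | 0.833 | 3.0 | 35.3 |
| oak | 1.33 | 4.3 | 24.3 |
| oak | 2.00 | 6.5 | 16.5 |
| oak | 2.50 | 7.4 | 13.5 |
| oak | 3.00 | 8.0 | 10.5 |

(scatter of a reading: 0.5 percentage points)

1. which flask leads in amount of target, in percent of the starting material charged ("all alike" within 1.5 percentage points) (summer / autumn / noon / midnight / all alike)
2. how much target is there at the end, in percent of the starting material charged: summer
3. how much target is there at the end, in percent of the starting material charged: autumn
4. how much target is there at the end, in percent of the starting material charged: noon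
5. how much target is there at the end, in percent of the starting material charged: midnight

- the earlier runs do not show what temperature does; that part of a forecast is a guess

Let s be the concentration of starting material. Early in oak there is almost no target, so plot the inverse of s against time. The slope gives a loss rate D·s·s, with D = 15.6 L mol⁻¹ min⁻¹. In ash, divide the target gained from 3.00 min to 6.00 min by the time and the mean s. This gives a target rate kT·s, with kT = 0.138 min⁻¹. Both are readings and carry their scatter.

Now form the split concentration, sx = kT/D, 8.88 mM, the s at which both roads run equally. The share going to target (a selectivity) is sx/(sx + s).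

Take the extremes. Feed endlessly slowly, so that s stays far under sx, and you are back in the one-step world. Add everything at once, then average the share as s falls from the charge to nothing: 27.7%. Ash reads 23.0% at 15.0 min.

Autumn lies between. Set feed equal to loss and s plateaus at 0.0345 M. Near the plateau s relaxes with a time constant of about 0.823 min, shorter than the feed time of 3.0 min, so s climbs through the feed and nears the plateau towards its end. Count the plateau share for what reacts during the feed and the all-at-once average for what stands afterwards. Earlier in the feed s stands lower, so the plateau share is on the low side. My autumn is 30.5%. Both runs used the same partner charge, so treat partner as untested. If the target step uses it, expect summer and midnight below ash. Guess noon near ash.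

The forecast chose autumn: summer 22%, autumn 33%, noon 29%, midnight 21.5%. On partner it said “dosing it wastes early material”. Its autumn stands above mine.

The flasks give summer 14.5%, autumn 30.1%, noon 22.4%, midnight 14.5%; autumn leads.

    starting material + partner + catalyst → catalyst + target (k = 3800 L² mol⁻² min⁻¹, Ea = 40.0 kJ mol⁻¹)
    second substrate + partner + catalyst → catalyst + second product (k = 19000 L² mol⁻² min⁻¹, Ea = 35.0 kJ mol⁻¹)
    2 starting material → homo dimer (k = 7.60 L mol⁻¹ min⁻¹, Ea = 36.0 kJ mol⁻¹)
    catalyst ⇌ dormant form (K = 6.60, k = 0.340 min⁻¹, Ea = 74.0 kJ mol⁻¹, ΔH = −19.0 kJ mol⁻¹)
    partner + precatalyst → catalyst + spent reagent (k = 1.30 L mol⁻¹ min⁻¹, Ea = 63.0 kJ mol⁻¹)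
    (constants at 5 °C)

Autumn's mean s over the first 3.0 min is 0.0226 M, which gives a share of 28.2%. The target step above takes partner, so scale sx with the partner charge and hold the catalyst. The neighbour flask is autumn with 0.13 M of partner. Its sx becomes 5.50 mM. Keep autumn's mean s, and the share falls to 19.6%. The neighbour flask holds less target than that: 14.4% at 15.0 min, with 5.25% of its starting material left.

(The numbers in the tables come from a simulation from invented constants, and the scatter is random.)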